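One percent of the E charged was the unit of every reading I had, with D counted in Z, and I reasoned in fractions of that charge.

| flask | E | X | L | J | temperature | remark | time |
|---|---|---|---|---|---|---|---|
| eta | 0.10 M | 1.8 equiv | 0.059 mol% | 3.3 mol% | −5 °C | run made earlier |  |
| alpha | 0.15 M | 1.8 equiv | 0.059 mol% | 3.3 mol% | 15 °C | run made earlier |  |
| birch | 0.20 M | 1.80 equiv | 0.059 mol% | 3.3 mol% |  | at 0 °C until 40 min, from then on at 30 °C | 1.0 h |
| maple | 0.20 M | 1.80 equiv | 0.059 mol% | 3.3 mol% | 0 °C |  | 1.0 h |
| larch | 0.20 M | 1.80 equiv | 0.059 mol% | 3.3 mol% | 30 °C |  | 1.0 h |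

| run | time / min | Z / % | E / % |
|---|---|---|---|
| eta | 4.00 | 0 | 91 |
| eta | 12.0 | 0 | 68 |
| eta | 20.0 | 0 | 56 |
| eta | 30.0 | 0 | 41 |
| eta | 50.0 | 7 | 24 |
| alpha | 5.00 | 1 | 47 |
| alpha | 10.0 | 7 | 22 |
| alpha | 15.0 | 16 | 11 |
| alpha | 20.0 | 20 | 9 |
| alpha | 25.0 | 25 | 0 |

(readings scatter by 2 percentage points)

- a species is counted by the E in it: one Q counts as two
- amounts and yields of Z count D too
- given per volume of solution although it is solid: D
- reactions considered so far: E + L -> L + G; X + J + G -> J + Z; D <-> Z; E + G -> Q

1. the best flask by amount of Z, in percent of the E charged; "all alike" if 1.5 percentage points covers them all (birch / maple / larch / all alike)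
2. amount of Z at the end, in percent of the E charged, birch
3. amount of Z at the end, in percent of the E charged, maple
4. amount of Z at the end, in percent of the E charged, larch

The reactions considered took E to G under L, took G with X to Z under J, and took E with G to Q, while Z passed to and from D. The bench habit is to call a reaction over when the E is gone. In the alpha run I read a first-order constant for E of 0.145 min⁻¹, and by that habit the run had finished at 25.0 min, with E at 0%. But Z then stood at 25%, which was 25.0% of the E consumed, so as a guide to Z the habit failed in the alpha run.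

I set the zero of my scale at a ratio of 1, with G leaving as fast as E. From 10.0 min to 25.0 min Z rose by 0.0120 min⁻¹ of the charge, while the part that was neither E nor Z averaged 73.0%. Taking that part as G, which ignores any Q in it, I read 0.0164 min⁻¹, so by these scattered readings of the alpha run G left 8.83 times more slowly than E went.

X and J are both dosed on E, so for 0.20 M I multiplied this constant by 1.78. I assumed a factor of 2 per 10 °C, which gave 2.83 between the alpha temperature and either flask temperature. I kept 0.0827 min⁻¹ at 30 °C as the passage constant, the pseudo-first-order fraction of G going on to Z per minute, and 0.0103 min⁻¹ at 0 °C. Its passage share, one minus the exponential of minus the constant times the time, ignored the delay while E is consumed. It came to 99.3% for larch, 87.3% for birch and 46.2% for maple. The readings were of Z and E, with none of Q or G, so I drew no yields from these shares.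

The forecast, with numbers of its own, named larch, with 58% for birch, 45% for maple and 67% for larch, on the ground that “G→Z is the slow step, so warmth helps most”.

The flasks gave 75.6% in birch, 40.4% in maple and 72.3% in larch, so birch came first.

    E + L → L + G (k = 11.0 M⁻¹ s⁻¹, Ea = 37.0 kJ mol⁻¹)
    X + J + G → J + Z (k = 0.100 M⁻² s⁻¹, Ea = 47.0 kJ mol⁻¹)
    D ⇌ Z, rate k3*(cs3 - [Z]) while solid is left; crystals form when [Z] > cs3 (solubility = 2.40 mM, k = 0.0450 s⁻¹)
    E + G → Q (k = 7.90 × 10⁻⁴ M⁻¹ s⁻¹, Ea = 69.0 kJ mol⁻¹)
    (constants at 0 °C)

Larch ended with Q at 26.7% against 10.2% in birch, and its Z made 98.6% of Z plus G, beside my share of 99.3%. The neighbour was larch with 0.050 M of E, its equivalents and loadings held. Its passage constant, scaled by the square of the charge ratio, came to 0.00517 min⁻¹, less than the 0.0827 min⁻¹ of larch, which gave a share of 26.7% over 1.0 h. That neighbour ended with Q at 29.6%, G at 50.1% and Z at 20.2%, so its Z made 28.7% of Z plus G.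

(Readings and results were generated by integration from invented constants.)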